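**Retrosynthetic overview**
1. The last disconnection is the aryl silyl ether of 20. Before it, ring A (the enolised 2-propanoyl-4,4-dimethylcyclohexane-1,3,5-trione) is cut twice in a convergent [3+3]: between the propanoyl-bearing carbon and one ring carbonyl, and between the C(CH3)2 carbon and the other. This gives malonyl bis-electrophile 11 and three-carbon bis-nucleophile 16.
2. Enabling feature: in ring A the carbon carrying the CH2 bridge lies between two carbonyl carbons (a malonyl unit), the third ring carbonyl is flanked by the two nucleophilic carbons, and the quaternary C(CH3)2 carbon rules out aromatisation and an aromatic pyranone. In ring B (the benzene ring) the hydroxyl oxygen ortho to both the CH2 bridge and the acetyl-bearing carbon can be tied to one malonyl carbonyl as a six-membered aryl lactone (ring D, absent from the target). Ring D activates that carbonyl, masks the phenol and is opened in the key step.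
3. 11 comes from phloroacetophenone by para-O-silylation, chromene annulation (ring C), Mannich reaction, Meldrum's acid alkylation with lactonisation (ring D) and acid chloride formation. 16 comes from but-1-yne and 2-methylpropanoyl chloride through a vinylogous amide that masks the propanoyl group.
4. Order of ring formation: ring C (step 2), temporary ring D (step 4), ring A with opening of ring D (step 8).

Key step: step 8

Remark: the target has no stereocentre and is drawn as one of its enol tautomers; 10, 11 and 17 are racemic at the malonyl carbon, which becomes an enol carbon in step 8, and the exocyclic alkene geometry of 19 is not defined.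

**Step 1**
Reactants: 1 1-(2,4,6-trihydroxyphenyl)ethan-1-one
Product: 2 1-[2,6-dihydroxy-4-(triisopropylsilyloxy)phenyl]ethan-1-one
Conditions: iPr3SiCl (1.05 equiv), imidazole, DMF, 0 °C
Reagents that add atoms: chlorotriisopropylsilane, CC(C)[Si](Cl)(C(C)C)C(C)C
Why: Silyl ether formation should occur only at the para hydroxyl, the one phenol of 1 that is not hydrogen-bonded to the acetyl group and the most acidic and least hindered towards the bulky silyl chloride.

**Step 2**
Reactants: 2 1-[2,6-dihydroxy-4-(triisopropylsilyloxy)phenyl]ethan-1-one; 3 3-methylbut-2-enal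
Product: 4 1-[7-hydroxy-2,2-dimethyl-5-(triisopropylsilyloxy)-2H-chromen-8-yl]ethan-1-one
Conditions: ethylenediammonium diacetate (10 mol%), toluene, 110 °C
Reagents that add atoms: none
Why: Knoevenagel-type condensation at a ring carbon ortho to a free hydroxyl, dehydration to an ortho-quinone methide and oxa-6π electrocyclisation (chromene annulation of a phenol with an enal) should close ring C onto an oxygen ortho to the acetyl group, the only regiochemistry possible because the other flanking oxygen is silylated.

**Step 3**
Reactants: 4 1-[7-hydroxy-2,2-dimethyl-5-(triisopropylsilyloxy)-2H-chromen-8-yl]ethan-1-one; 5 N,N-dimethylmethyleneiminium iodide (Eschenmoser's salt)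
Product: 6 1-{6-[(dimethylamino)methyl]-7-hydroxy-2,2-dimethyl-5-(triisopropylsilyloxy)-2H-chromen-8-yl}ethan-1-one
Conditions: Et3N, CH2Cl2, 0 °C to rt
Reagents that add atoms: none
Why: Mannich aminomethylation should occur at the single free position of ring B, which is ortho to the free hydroxyl and activated by three oxygen substituents.

**Step 4**
Reactants: 6 1-{6-[(dimethylamino)methyl]-7-hydroxy-2,2-dimethyl-5-(triisopropylsilyloxy)-2H-chromen-8-yl}ethan-1-one; 7 2,2-dimethyl-1,3-dioxane-4,6-dione (Meldrum's acid)
Product: 10 rac-10-acetyl-8,8-dimethyl-2-oxo-5-(triisopropylsilyloxy)-3,4-dihydro-2H,8H-pyrano[3,2-g]chromene-3-carboxylic acid, via ortho-quinone methide 8 (not isolated), via Meldrum's acid adduct 9 (not isolated)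
Conditions: 7 (2 equiv), MeCN, 70 °C; then AcOH, 60 °C
Reagents that add atoms: none
Why: Thermal loss of dimethylamine from the phenolic Mannich base gives ortho-quinone methide 8, Michael addition of Meldrum's acid gives 9, and attack of the neighbouring phenol on a dioxanedione carbonyl with loss of acetone (acyl substitution) should close the six-membered aryl lactone, ring D, and leave the other malonyl carbonyl as the free acid.

**Step 5**
Reactants: 10 rac-10-acetyl-8,8-dimethyl-2-oxo-5-(triisopropylsilyloxy)-3,4-dihydro-2H,8H-pyrano[3,2-g]chromene-3-carboxylic acid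
Product: 11 rac-10-acetyl-8,8-dimethyl-2-oxo-5-(triisopropylsilyloxy)-3,4-dihydro-2H,8H-pyrano[3,2-g]chromene-3-carbonyl chloride
Conditions: 1-chloro-N,N,2-trimethylprop-1-en-1-amine, CH2Cl2, 0 °C to rt
Reagents that add atoms: 1-chloro-N,N,2-trimethylprop-1-en-1-amine (Ghosez's reagent), CC(C)=C(Cl)N(C)C
Why: Ghosez's reagent converts a carboxylic acid into its chloride under neutral conditions without HCl, which should spare the silyl ether, the chromene and the lactone, and 11 is used directly.

**Step 6**
Reactants: 12 2-methylpropanoyl chloride; 13 but-1-yne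
Product: 15 (4E)-5-(dimethylamino)-2-methylhept-4-en-3-one, via 2-methylhept-4-yn-3-one 14 (not isolated)
Conditions: PdCl2(PPh3)2 (2 mol%), CuI (4 mol%), Et3N (1.05 equiv), THF, rt; then Me2NH (2 M in THF), rt
Reagents that add atoms: dimethylamine, CNC
Why: Acyl Sonogashira coupling followed by conjugate addition of the secondary amine to the ynone should place the nitrogen only on the ethyl-bearing carbon and give the E vinylogous amide, the thermodynamically preferred geometry of a push-pull alkene with the amino group trans to the carbonyl.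

**Step 7**
Reactants: 15 (4E)-5-(dimethylamino)-2-methylhept-4-en-3-one
Product: 16 tert-butyl{[(4E)-5-(dimethylamino)-2-methylhepta-2,4-dien-3-yl]oxy}dimethylsilane
Conditions: KN(SiMe3)2, THF, −78 °C; then tBuMe2SiCl, −78 °C to rt
Reagents that add atoms: tert-butylchlorodimethylsilane, CC(C)(C)[Si](C)(C)Cl
Why: Kinetic deprotonation of a vinylogous amide occurs at the α'-carbon, here the isopropyl methine (as in Stork–Danheiser α'-alkylation), and O-silylation of the cross-conjugated enolate should give the 1-amino-3-siloxy-1,3-diene with the enamine geometry unchanged.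

**Step 8**
Reactants: 11 rac-10-acetyl-8,8-dimethyl-2-oxo-5-(triisopropylsilyloxy)-3,4-dihydro-2H,8H-pyrano[3,2-g]chromene-3-carbonyl chloride; 16 tert-butyl{[(4E)-5-(dimethylamino)-2-methylhepta-2,4-dien-3-yl]oxy}dimethylsilane
Product: 20 2-{[8-acetyl-7-hydroxy-2,2-dimethyl-5-(triisopropylsilyloxy)-2H-chromen-6-yl]methyl}-3,5-dihydroxy-4,4-dimethyl-6-propanoylcyclohexa-2,5-dien-1-one, via keto lactone 17 (not isolated), via acylketene 18 (not isolated), via aminopropylidene trione 19 (not isolated)
Conditions: 16 (1.3 equiv), CH2Cl2, −78 to 0 °C; then Et3N (0.2 equiv), 40 °C; then 1 M HCl, THF, rt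
Reagents that add atoms: water, O
Why: Proposed new method: the siloxy-bearing terminus of 16 (the future C(CH3)2 carbon, activated by both the silyl enol ether and the vinylogous amine) should C-acylate with the acid chloride of 11 with loss of the silyl group (Mukaiyama-type Claisen acylation, as in the uncatalysed acylation of 1,3-bis-silyl dienol ethers with malonyl chlorides) to give 17; base then removes the malonyl proton of 17 and expels the ortho-acyl aryloxide (E1cB opening of the temporary lactone, as known for aryl β-keto esters) to give acylketene 18, whose ketene carbon is attacked by the enaminone α-carbon to close ring A, and acid hydrolysis of the resulting vinylogous amide 19 unmasks the propanoyl group. The closest known reaction type is the Effenberger cyclisation, in which a silyl enol ether and malonyl dichloride form the same two carbon–carbon bonds of a cyclohexane-1,3,5-trione by α,α'-double acylation, and the second acylation mirrors the Claisen cyclisation of a tetraketide to an acylphloroglucinol. Ring A closes in a 6-(enolexo)-exo-dig mode on the ketene carbon (exo-trig if the lactone carbonyl is attacked directly), helped by the gem-dimethyl group. No stereocentre is created, since the malonyl stereocentre of 17 becomes an enol carbon and 20 is achiral. The step needs three selectivities: diene terminus before central carbon (secured by the silyl enol ether and by the conjugated vinylogous amide that results), acid chloride before lactone (secured by their large reactivity gap, which orders the two acylations), and carbon over oxygen closure (secured by the tertiary amino group, since O-acylation gives only a reversible zwitterion whereas C-acylation ends in a neutral, strongly stabilised vinylogous amide, and by the quaternary carbon, which excludes an aromatic pyranone).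

**Step 9**
Reactants: 20 2-{[8-acetyl-7-hydroxy-2,2-dimethyl-5-(triisopropylsilyloxy)-2H-chromen-6-yl]methyl}-3,5-dihydroxy-4,4-dimethyl-6-propanoylcyclohexa-2,5-dien-1-one
Product: 21 2-[(8-acetyl-5,7-dihydroxy-2,2-dimethyl-2H-chromen-6-yl)methyl]-3,5-dihydroxy-4,4-dimethyl-6-propanoylcyclohexa-2,5-dien-1-one (target, CNP0153527.0)
Conditions: Bu4NF, AcOH, THF, 0 °C
Reagents that add atoms: none
Why: Fluoride-mediated cleavage of the aryl silyl ether, buffered with acetic acid so that the acidic enol and the methylene-bridged phenols are not exposed to base, should release the last hydroxyl and give the target.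

**Compound list**
1 | 1-(2,4,6-trihydroxyphenyl)ethan-1-one (2',4',6'-trihydroxyacetophenone) | CC(=O)c1c(O)cc(O)cc1O | starting material
2 | 1-[2,6-dihydroxy-4-(triisopropylsilyloxy)phenyl]ethan-1-one | CC(=O)c1c(O)cc(O[Si](C(C)C)(C(C)C)C(C)C)cc1O | intermediate
3 | 3-methylbut-2-enal | CC(C)=CC=O | starting material
4 | 1-[7-hydroxy-2,2-dimethyl-5-(triisopropylsilyloxy)-2H-chromen-8-yl]ethan-1-one | CC(=O)c1c(O)cc(O[Si](C(C)C)(C(C)C)C(C)C)c2C=CC(C)(C)Oc12 | intermediate
5 | N,N-dimethylmethyleneiminium iodide (Eschenmoser's salt) | C[N+](C)=C.[I-] | starting material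
6 | 1-{6-[(dimethylamino)methyl]-7-hydroxy-2,2-dimethyl-5-(triisopropylsilyloxy)-2H-chromen-8-yl}ethan-1-one | CC(=O)c1c(O)c(CN(C)C)c(O[Si](C(C)C)(C(C)C)C(C)C)c2C=CC(C)(C)Oc12 | intermediate
7 | 2,2-dimethyl-1,3-dioxane-4,6-dione (Meldrum's acid) | CC1(C)OC(=O)CC(=O)O1 | starting material
8 | 8-acetyl-2,2-dimethyl-6-methylidene-5-(triisopropylsilyloxy)-2H-chromen-7(6H)-one | CC(=O)C1=C2OC(C)(C)C=CC2=C(O[Si](C(C)C)(C(C)C)C(C)C)C(=C)C1=O | intermediate
9 | 5-{[8-acetyl-7-hydroxy-2,2-dimethyl-5-(triisopropylsilyloxy)-2H-chromen-6-yl]methyl}-2,2-dimethyl-1,3-dioxane-4,6-dione | CC(=O)c1c(O)c(CC2C(=O)OC(C)(C)OC2=O)c(O[Si](C(C)C)(C(C)C)C(C)C)c2C=CC(C)(C)Oc12 | intermediate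
10 | rac-10-acetyl-8,8-dimethyl-2-oxo-5-(triisopropylsilyloxy)-3,4-dihydro-2H,8H-pyrano[3,2-g]chromene-3-carboxylic acid | CC(=O)c1c2OC(=O)C(C(=O)O)Cc2c(O[Si](C(C)C)(C(C)C)C(C)C)c2C=CC(C)(C)Oc12 | intermediate
11 | rac-10-acetyl-8,8-dimethyl-2-oxo-5-(triisopropylsilyloxy)-3,4-dihydro-2H,8H-pyrano[3,2-g]chromene-3-carbonyl chloride | CC(=O)c1c2OC(=O)C(C(Cl)=O)Cc2c(O[Si](C(C)C)(C(C)C)C(C)C)c2C=CC(C)(C)Oc12 | intermediate
12 | 2-methylpropanoyl chloride | CC(C)C(Cl)=O | starting material
13 | but-1-yne | CCC#C | starting material
14 | 2-methylhept-4-yn-3-one | CCC#CC(=O)C(C)C | intermediate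
15 | (4E)-5-(dimethylamino)-2-methylhept-4-en-3-one | CC/C(=C\C(=O)C(C)C)N(C)C | intermediate
16 | tert-butyl{[(4E)-5-(dimethylamino)-2-methylhepta-2,4-dien-3-yl]oxy}dimethylsilane | CC/C(=C\C(O[Si](C)(C)C(C)(C)C)=C(C)C)N(C)C | intermediate
17 | rac-10-acetyl-3-[(4E)-5-(dimethylamino)-2,2-dimethyl-3-oxohept-4-enoyl]-8,8-dimethyl-5-(triisopropylsilyloxy)-3,4-dihydro-2H,8H-pyrano[3,2-g]chromen-2-one | CC/C(=C\C(=O)C(C)(C)C(=O)C1Cc2c(O[Si](C(C)C)(C(C)C)C(C)C)c3C=CC(C)(C)Oc3c(C(C)=O)c2OC1=O)N(C)C | intermediate
18 | (6E)-2-{[8-acetyl-7-hydroxy-2,2-dimethyl-5-(triisopropylsilyloxy)-2H-chromen-6-yl]methyl}-7-(dimethylamino)-4,4-dimethylnona-1,6-diene-1,3,5-trione | CC/C(=C\C(=O)C(C)(C)C(=O)C(=C=O)Cc1c(O)c(C(C)=O)c2OC(C)(C)C=Cc2c1O[Si](C(C)C)(C(C)C)C(C)C)N(C)C | intermediate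
19 | 6-{[8-acetyl-7-hydroxy-2,2-dimethyl-5-(triisopropylsilyloxy)-2H-chromen-6-yl]methyl}-2-[1-(dimethylamino)propylidene]-5-hydroxy-4,4-dimethylcyclohex-5-ene-1,3-dione | CCC(N(C)C)=C1C(=O)C(C)(C)C(O)=C(Cc2c(O)c(C(C)=O)c3OC(C)(C)C=Cc3c2O[Si](C(C)C)(C(C)C)C(C)C)C1=O | intermediate
20 | 2-{[8-acetyl-7-hydroxy-2,2-dimethyl-5-(triisopropylsilyloxy)-2H-chromen-6-yl]methyl}-3,5-dihydroxy-4,4-dimethyl-6-propanoylcyclohexa-2,5-dien-1-one | CCC(=O)C1=C(O)C(C)(C)C(O)=C(Cc2c(O)c(C(C)=O)c3OC(C)(C)C=Cc3c2O[Si](C(C)C)(C(C)C)C(C)C)C1=O | intermediate
21 | 2-[(8-acetyl-5,7-dihydroxy-2,2-dimethyl-2H-chromen-6-yl)methyl]-3,5-dihydroxy-4,4-dimethyl-6-propanoylcyclohexa-2,5-dien-1-one | CCC(=O)C1=C(O)C(C)(C)C(O)=C(Cc2c(O)c3c(c(C(C)=O)c2O)OC(C)(C)C=C3)C1=O | target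

**Step count and risks**
Total steps: 9. Longest linear sequence: 7 steps (steps 1, 2, 3, 4, 5, 8 and 9).

Steps most likely to fail:

1. Step 8 (proposed new method). What may go wrong: proton transfer from the acidic acid chloride to the basic diene (ketene formation and oligomerisation) in place of C-acylation at the hindered diene terminus, or closure through the vinylogous amide oxygen rather than carbon once the lactone has opened. Fallback with known chemistry, which forms the methylene bridge instead of ring A: it sets out from 6 and comes back at 20. Commercial 1-(2,4,6-trihydroxyphenyl)propan-1-one would be C-methylated twice at one ring carbon (MeI, NaOMe, MeOH, rt) to 3,5-dihydroxy-4,4-dimethyl-2-propanoylcyclohexa-2,5-dien-1-one F1. Heating F1 with Mannich base 6 (dioxane, 90 °C) should generate ortho-quinone methide 8 and add the free ring carbon of F1 to it (Michael addition), which would give 20 ready for step 9.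

2. Step 7. What may go wrong: deprotonation at the CH2 of the ethyl group (γ-position) in competition with the hindered isopropyl methine, which would give an isomeric amino diene and later closure on the wrong carbon. Fallback that fixes the enol ether position by hydride delivery instead of deprotonation: it sets out from 13 and comes back at 16. But-1-yne 13 would be coupled with 2-methylprop-2-enoyl chloride (PdCl2(PPh3)2, CuI, Et3N, THF, rt) to 2-methylhept-1-en-4-yn-3-one F2. Addition of dimethylamine (1 equiv, −20 °C) to the ynone would give (4E)-5-(dimethylamino)-2-methylhepta-1,4-dien-3-one F3. 1,4-Hydrosilylation of the isopropenyl ketone of F3 (tBuMe2SiH, RhCl(PPh3)3 cat., benzene, 50 °C) should place hydrogen on the terminal methylene carbon and silicon on oxygen and so give 16.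

3. Step 4. What may go wrong: slow amine elimination from the chelated, hindered Mannich base, a second alkylation of Meldrum's acid by another quinone methide, or decarboxylation of the half-acid on heating. Fallback through an aldehyde instead of a quinone methide: it sets out from 4 and comes back at 9. Magnesium-mediated ortho-formylation of 4 (MgCl2, Et3N, paraformaldehyde, MeCN, reflux) would give 8-acetyl-7-hydroxy-2,2-dimethyl-5-(triisopropylsilyloxy)-2H-chromene-6-carbaldehyde F4. Reductive Knoevenagel alkylation of Meldrum's acid 7 with F4 and Hantzsch ester (L-proline cat., EtOH, rt) should give adduct 9, which lactonises to 10 on warming with AcOH as in step 4.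

**Further compounds**
F1 | step 8 | 3,5-dihydroxy-4,4-dimethyl-2-propanoylcyclohexa-2,5-dien-1-one | CCC(=O)C1=C(O)C(C)(C)C(O)=CC1=O
F2 | step 7 | 2-methylhept-1-en-4-yn-3-one | CCC#CC(=O)C(C)=C
F3 | step 7 | (4E)-5-(dimethylamino)-2-methylhepta-1,4-dien-3-one | CC/C(=C\C(=O)C(C)=C)N(C)C
F4 | step 4 | 8-acetyl-7-hydroxy-2,2-dimethyl-5-(triisopropylsilyloxy)-2H-chromene-6-carbaldehyde | CC(=O)c1c(O)c(C=O)c(O[Si](C(C)C)(C(C)C)C(C)C)c2C=CC(C)(C)Oc12
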